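## Retrosynthetic overview

1. The target is treated as a head-to-tail [7.7]paracyclophane. Carbamates and phenols are unveiled last (TIPS off, carbamoylation, MOM off); the chloride is installed before fragment union.
2. Both arenes come from 3,5-dihydroxybenzaldehyde. The only ring formed is the 22-membered cyclophane, closed by ring-closing metathesis at C17=C18 after a Julia–Kocienski union at C4=C5; both olefins are then hydrogenated.
3. The union partners are sulfone 18 (ring B, butyl arm) and aldehyde 29 (ring A, chlorobutyl arm), both made from one common aldehyde 10.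
4. C7 and C20 are set by Eschenmoser–Claisen 1,3-chirality transfer from allylic alcohols of opposite configuration: CBS reduction for the ring B series, ketoreductase reduction of a β-keto ester for the ring A series.
5. C1/C2 (= C14/C15) come from a chiral phosphoric acid-catalysed (Z)-crotylboration, followed by ortho-lithiation/formylation between the two MOM ethers.

Assumption: the descriptors in the SMILES are taken literally, (1R,2S,7S,14R,15S,20S) in the numbering below, so the butyl- and chlorobutyl-bearing benzylic carbons have opposite spatial sense and need enantiomeric allylic alcohols.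

Numbering: bridge 1 = C1(O)–C2(Me)–C3…C6–C7(Bu), with C1 on ring A and C7 on ring B; bridge 2 = C14(O)–C15(Me)–C16…C19–C20(4-chlorobutyl), with C14 on ring B and C20 on ring A.

Abbreviations: MOM = CH2OCH3; TBS = Si(t-Bu)Me2; TIPS = Si(i-Pr)3; PT = 1-phenyl-1H-tetrazol-5-yl; Ar = 4-[(1R,2S)-4-(TBSO)-2-methyl-1-(TIPSO)butyl]-2,6-bis(MOMO)phenyl.

## Route

### Common aldehyde 10 (steps 1–6)

Step 1
Reactants: 1 3,5-dihydroxybenzaldehyde
Product: 2 3,5-bis(methoxymethoxy)benzaldehyde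
Conditions: MOMCl, i-Pr2NEt, CH2Cl2, 0 °C → rt
Reagents that add atoms: chloromethyl methyl ether, COCCl
Why: Phenol O-alkylation (MOM protection) gives ethers that later direct ortho-lithiation and leave under mild acid.

Step 2
Reactants: 2 3,5-bis(methoxymethoxy)benzaldehyde
Product: 4 (1R,2S)-1-[3,5-bis(methoxymethoxy)phenyl]-2-methylbut-3-en-1-ol, via pinacol borate ester 3 (not isolated)
Conditions: (Z)-crotyl-B(pin), (R)-TRIP (5 mol%), toluene, −30 °C; aqueous work-up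
Reagents that add atoms: (Z)-crotylboronic acid pinacol ester, C/C=C\CB1OC(C)(C)C(C)(C)O1
Why: Chiral phosphoric acid-catalysed crotylboration through a closed chair transition state: the (Z)-boronate gives the syn Me/OH pair and (R)-TRIP steers addition to the re face, setting C1 (R) and C2 (S) together.

Step 3
Reactants: 4 (1R,2S)-1-[3,5-bis(methoxymethoxy)phenyl]-2-methylbut-3-en-1-ol
Product: 5 {[(1R,2S)-1-[3,5-bis(methoxymethoxy)phenyl]-2-methylbut-3-en-1-yl]oxy}triisopropylsilane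
Conditions: TIPSOTf, 2,6-lutidine, CH2Cl2, 0 °C
Reagents that add atoms: triisopropylsilyl trifluoromethanesulfonate, CC(C)[Si](OS(=O)(=O)C(F)(F)F)(C(C)C)C(C)C
Why: Silylation with a silyl triflate protects the hindered benzylic alcohol as a bulky ether that survives later removal of primary TBS groups.

Step 4
Reactants: 5 {[(1R,2S)-1-[3,5-bis(methoxymethoxy)phenyl]-2-methylbut-3-en-1-yl]oxy}triisopropylsilane
Product: 7 (3S,4R)-4-[3,5-bis(methoxymethoxy)phenyl]-3-methyl-4-(triisopropylsilyloxy)butan-1-ol, via B-alkyl-9-BBN borane 6 (not isolated)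
Conditions: 9-BBN, THF, 0 °C → rt; then NaOH, H2O2, 0 °C
Reagents that add atoms: hydrogen peroxide, OO; 9-borabicyclo[3.3.1]nonane, B1C2CCCC1CCC2 (its atoms stay only in 6)
Why: Anti-Markovnikov hydroboration–oxidation with bulky 9-BBN puts the hydroxyl on the terminal carbon (future C4/C17) without touching the stereocentres.

Step 5
Reactants: 7 (3S,4R)-4-[3,5-bis(methoxymethoxy)phenyl]-3-methyl-4-(triisopropylsilyloxy)butan-1-ol
Product: 8 (1R,2S)-1-[3,5-bis(methoxymethoxy)phenyl]-4-(tert-butyldimethylsilyloxy)-2-methyl-1-(triisopropylsilyloxy)butane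
Conditions: TBSCl, imidazole, DMF, rt
Reagents that add atoms: tert-butyldimethylsilyl chloride, CC(C)(C)[Si](C)(C)Cl
Why: Standard silylation of the primary alcohol gives a base-stable ether that fluoride removes selectively later.

Step 6
Reactants: 8 (1R,2S)-1-[3,5-bis(methoxymethoxy)phenyl]-4-(tert-butyldimethylsilyloxy)-2-methyl-1-(triisopropylsilyloxy)butane
Product: 10 Ar–CHO, 4-[(1R,2S)-4-(tert-butyldimethylsilyloxy)-2-methyl-1-(triisopropylsilyloxy)butyl]-2,6-bis(methoxymethoxy)benzaldehyde, via 4-lithio arene 9 (not isolated)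
Conditions: n-BuLi, TMEDA, THF, 0 °C; then DMF, −78 °C → rt
Reagents that add atoms: N,N-dimethylformamide, CN(C)C=O; n-butyllithium, [Li]CCCC (lithium stays only in 9)
Why: Directed ortho-metalation lithiates the position flanked by the two MOM ethers and the aryllithium is formylated by DMF.

### Ring B series: sulfone 18 (steps 7–13)

Step 7
Reactants: 10 Ar–CHO
Product: 11 (1E)-1-Ar-pent-1-en-3-one
Conditions: dimethyl (2-oxobutyl)phosphonate, NaH, THF, 0 → 40 °C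
Reagents that add atoms: dimethyl (2-oxobutyl)phosphonate, CCC(=O)CP(=O)(OC)OC
Why: Horner–Wadsworth–Emmons olefination of the aryl aldehyde gives the (E)-enone.

Step 8
Reactants: 11 (1E)-1-Ar-pent-1-en-3-one
Product: 12 (1E,3R)-1-Ar-pent-1-en-3-ol
Conditions: (S)-2-methyl-CBS-oxazaborolidine (20 mol%), catecholborane, toluene, −78 °C
Reagents that add atoms: none
Why: Corey–Bakshi–Shibata reduction: the oxazaborolidine distinguishes the large aryl-vinyl group from the small ethyl group and delivers hydride to the face that gives the 3R allylic alcohol, without 1,4-reduction.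

Step 9
Reactants: 12 (1E,3R)-1-Ar-pent-1-en-3-ol
Product: 14 (3R,4E)-3-Ar-N,N-dimethylhept-4-enamide, via ketene N,O-acetal 13 (not isolated)
Conditions: MeC(OMe)2NMe2, xylenes, 140 °C (MeOH distilled off)
Reagents that add atoms: N,N-dimethylacetamide dimethyl acetal, COC(C)(OC)N(C)C
Why: Eschenmoser–Claisen rearrangement: the ketene N,O-acetal rearranges suprafacially through a chair with ethyl equatorial, so the carbinol configuration is transferred to the new benzylic centre (future C7) and an (E)-olefin remains.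

Step 10
Reactants: 14 (3R,4E)-3-Ar-N,N-dimethylhept-4-enamide
Product: 15 (3S)-3-Ar-N,N-dimethylheptanamide
Conditions: H2 (1 atm), 5% Pt/C, EtOAc, rt
Reagents that add atoms: none
Why: Heterogeneous catalytic hydrogenation saturates the olefin to the n-butyl chain (descriptor changes only by CIP rank), and Pt/C spares the benzylic C–O bond.

Step 11
Reactants: 15 (3S)-3-Ar-N,N-dimethylheptanamide
Product: 16 (3S)-3-Ar-heptan-1-ol
Conditions: LiEt3BH, THF, 0 °C → rt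
Reagents that add atoms: none
Why: Triethylborohydride reduction of the tertiary amide proceeds with C–N cleavage to the primary alcohol (future C5).

Step 12
Reactants: 16 (3S)-3-Ar-heptan-1-ol
Product: 17 5-{[(3S)-3-Ar-heptyl]sulfanyl}-1-phenyl-1H-tetrazole
Conditions: PT-SH, PPh3, DIAD, THF, 0 °C → rt
Reagents that add atoms: 1-phenyl-1H-tetrazole-5-thiol, Sc1nnnn1-c1ccccc1
Why: Mitsunobu thioetherification of the primary alcohol with the acidic tetrazole thiol.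

Step 13
Reactants: 17 5-{[(3S)-3-Ar-heptyl]sulfanyl}-1-phenyl-1H-tetrazole
Product: 18 5-{[(3S)-3-Ar-heptyl]sulfonyl}-1-phenyl-1H-tetrazole
Conditions: (NH4)6Mo7O24·4H2O (20 mol%), 30% H2O2, EtOH, 0 °C → rt
Reagents that add atoms: hydrogen peroxide, OO
Why: Molybdate-catalysed peroxide oxidation of the sulfide gives the Julia–Kocienski sulfone; no olefin is present to interfere.

### Ring A series: aldehyde 29 (steps 14–23)

Step 14
Reactants: 10 Ar–CHO
Product: 19 ethyl (4E)-5-Ar-3-oxopent-4-enoate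
Conditions: ethyl 4-(diethoxyphosphoryl)-3-oxobutanoate, NaH (2.2 equiv), THF, 0 °C → rt
Reagents that add atoms: ethyl 4-(diethoxyphosphoryl)-3-oxobutanoate, CCOC(=O)CC(=O)CP(=O)(OCC)OCC
Why: Horner–Wadsworth–Emmons olefination through the γ-carbanion of the phosphonoacetoacetate dianion gives the (E)-δ-aryl β-keto ester.

Step 15
Reactants: 19 ethyl (4E)-5-Ar-3-oxopent-4-enoate
Product: 20 ethyl (3S,4E)-5-Ar-3-hydroxypent-4-enoate
Conditions: ketoreductase (S-selective, NADPH-dependent), NADP+ (cat.), i-PrOH (15% v/v), DMSO (10% v/v), phosphate buffer pH 7.0, 30 °C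
Reagents that add atoms: none
Why: Enzymatic asymmetric ketone reduction by a ketoreductase (alcohol dehydrogenase class) with isopropanol-driven cofactor recycling delivers hydride to one face of the β-keto group, giving the 3S alcohol and leaving the conjugated olefin intact.

Step 16
Reactants: 20 ethyl (3S,4E)-5-Ar-3-hydroxypent-4-enoate
Product: 21 (3S,4E)-5-Ar-pent-4-ene-1,3-diol
Conditions: LiBH4, THF, 0 °C → rt
Reagents that add atoms: none
Why: Borohydride reduction of the ester gives the 1,3-diol without touching the allylic carbinol or the silyl and MOM ethers.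

Step 17
Reactants: 21 (3S,4E)-5-Ar-pent-4-ene-1,3-diol
Product: 22 (3S,4E)-5-Ar-3-hydroxypent-4-en-1-yl acetate
Conditions: AcCl (1.05 equiv), 2,4,6-collidine, CH2Cl2, −78 °C
Reagents that add atoms: acetyl chloride, CC(Cl)=O
Why: Kinetically selective acylation of the primary over the secondary allylic alcohol masks the future chloride position.

Step 18
Reactants: 22 (3S,4E)-5-Ar-3-hydroxypent-4-en-1-yl acetate
Product: 24 (3E,5S)-5-Ar-7-(dimethylamino)-7-oxohept-3-en-1-yl acetate, via ketene N,O-acetal 23 (not isolated)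
Conditions: MeC(OMe)2NMe2, xylenes, 140 °C (MeOH distilled off)
Reagents that add atoms: N,N-dimethylacetamide dimethyl acetal, COC(C)(OC)N(C)C
Why: Eschenmoser–Claisen rearrangement through the same chair transition state transfers the 3S carbinol configuration to the benzylic carbon (future C20), giving the spatial sense opposite to that in 14.

Step 19
Reactants: 24 (3E,5S)-5-Ar-7-(dimethylamino)-7-oxohept-3-en-1-yl acetate
Product: 25 (5R)-5-Ar-7-(dimethylamino)-7-oxoheptyl acetate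
Conditions: H2 (1 atm), 5% Pt/C, EtOAc, rt
Reagents that add atoms: none
Why: Catalytic hydrogenation saturates the olefin to the four-carbon arm (descriptor changes only by CIP rank).

Step 20
Reactants: 25 (5R)-5-Ar-7-(dimethylamino)-7-oxoheptyl acetate
Product: 26 (3R)-3-Ar-7-hydroxy-N,N-dimethylheptanamide
Conditions: K2CO3 (cat.), MeOH, rt
Reagents that add atoms: none
Why: Base-catalysed transesterification removes the acetate while the amide, silyl ethers and MOM ethers stay.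

Step 21
Reactants: 26 (3R)-3-Ar-7-hydroxy-N,N-dimethylheptanamide
Product: 27 (3R)-3-Ar-7-chloro-N,N-dimethylheptanamide
Conditions: PPh3, CCl4, CH2Cl2, 40 °C
Reagents that add atoms: carbon tetrachloride, ClC(Cl)(Cl)Cl
Why: Appel chlorination converts the primary alcohol into the primary chloride by SN2 displacement of the alkoxyphosphonium.

Step 22
Reactants: 27 (3R)-3-Ar-7-chloro-N,N-dimethylheptanamide
Product: 28 (3R)-7-chloro-3-{4-[(1R,2S)-4-hydroxy-2-methyl-1-(triisopropylsilyloxy)butyl]-2,6-bis(methoxymethoxy)phenyl}-N,N-dimethylheptanamide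
Conditions: HF·pyridine, pyridine, THF, 0 °C → rt
Reagents that add atoms: none
Why: Selective fluoride desilylation cleaves the unhindered primary TBS ether much faster than the hindered secondary TIPS ether.

Step 23
Reactants: 28 (3R)-7-chloro-3-{4-[(1R,2S)-4-hydroxy-2-methyl-1-(triisopropylsilyloxy)butyl]-2,6-bis(methoxymethoxy)phenyl}-N,N-dimethylheptanamide
Product: 29 (3R)-7-chloro-3-{2,6-bis(methoxymethoxy)-4-[(1R,2S)-2-methyl-4-oxo-1-(triisopropylsilyloxy)butyl]phenyl}-N,N-dimethylheptanamide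
Conditions: Dess–Martin periodinane, CH2Cl2, 0 °C → rt
Reagents that add atoms: none
Why: Dess–Martin oxidation gives the C4 aldehyde; the methyl-bearing centre is β to the carbonyl and cannot epimerise.

### Union, macrocyclisation and endgame (steps 24–33)

Step 24
Reactants: 18 5-{[(3S)-3-Ar-heptyl]sulfonyl}-1-phenyl-1H-tetrazole; 29 (3R)-7-chloro-3-{2,6-bis(methoxymethoxy)-4-[(1R,2S)-2-methyl-4-oxo-1-(triisopropylsilyloxy)butyl]phenyl}-N,N-dimethylheptanamide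
Product: 31 (3R)-3-{4-[(1R,2S,4E,7S)-7-Ar-2-methyl-1-(triisopropylsilyloxy)undec-4-en-1-yl]-2,6-bis(methoxymethoxy)phenyl}-7-chloro-N,N-dimethylheptanamide, via potassiated sulfone 30 (not isolated)
Conditions: KN(SiMe3)2, THF, −78 °C; then 29, −78 °C → rt
Reagents that add atoms: potassium bis(trimethylsilyl)amide, C[Si](C)(C)[N-][Si](C)(C)C.[K+] (potassium stays only in 30)
Why: Julia–Kocienski olefination (addition, Smiles rearrangement, loss of SO2 and tetrazolone) joins the two halves at C4=C5; the E isomer predominates and the geometry is erased later.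

Step 25
Reactants: 31 (3R)-3-{4-[(1R,2S,4E,7S)-7-Ar-2-methyl-1-(triisopropylsilyloxy)undec-4-en-1-yl]-2,6-bis(methoxymethoxy)phenyl}-7-chloro-N,N-dimethylheptanamide
Product: 32 (3R)-3-{4-[(1R,2S,4E,7S)-7-Ar-2-methyl-1-(triisopropylsilyloxy)undec-4-en-1-yl]-2,6-bis(methoxymethoxy)phenyl}-7-chloroheptanal
Conditions: Cp2Zr(H)Cl (2 equiv), THF, rt, 20 min; aqueous work-up
Reagents that add atoms: none
Why: Schwartz-reagent reduction of the tertiary amide stops at the aldehyde (C18) after hydrolysis and is much faster than hydrozirconation of the internal olefin.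

Step 26
Reactants: 32 (3R)-3-{4-[(1R,2S,4E,7S)-7-Ar-2-methyl-1-(triisopropylsilyloxy)undec-4-en-1-yl]-2,6-bis(methoxymethoxy)phenyl}-7-chloroheptanal
Product: 33 (3R)-7-chloro-3-{4-[(1R,2S,4E,7S)-7-{4-[(1R,2S)-4-hydroxy-2-methyl-1-(triisopropylsilyloxy)butyl]-2,6-bis(methoxymethoxy)phenyl}-2-methyl-1-(triisopropylsilyloxy)undec-4-en-1-yl]-2,6-bis(methoxymethoxy)phenyl}heptanal
Conditions: HF·pyridine, pyridine, THF, 0 °C → rt
Reagents that add atoms: none
Why: Selective fluoride desilylation frees the primary C17 alcohol and leaves both secondary TIPS ethers.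

Step 27
Reactants: 33 (3R)-7-chloro-3-{4-[(1R,2S,4E,7S)-7-{4-[(1R,2S)-4-hydroxy-2-methyl-1-(triisopropylsilyloxy)butyl]-2,6-bis(methoxymethoxy)phenyl}-2-methyl-1-(triisopropylsilyloxy)undec-4-en-1-yl]-2,6-bis(methoxymethoxy)phenyl}heptanal
Product: 34 (3R)-7-chloro-3-{4-[(1R,2S,4E,7S)-7-{2,6-bis(methoxymethoxy)-4-[(1R,2S)-2-methyl-4-oxo-1-(triisopropylsilyloxy)butyl]phenyl}-2-methyl-1-(triisopropylsilyloxy)undec-4-en-1-yl]-2,6-bis(methoxymethoxy)phenyl}heptanal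
Conditions: Dess–Martin periodinane, CH2Cl2, 0 °C → rt
Reagents that add atoms: none
Why: Dess–Martin oxidation gives the C17/C18 dialdehyde, in which both stereocentres next to the chains are β to the carbonyls.

Step 28
Reactants: 34 (3R)-7-chloro-3-{4-[(1R,2S,4E,7S)-7-{2,6-bis(methoxymethoxy)-4-[(1R,2S)-2-methyl-4-oxo-1-(triisopropylsilyloxy)butyl]phenyl}-2-methyl-1-(triisopropylsilyloxy)undec-4-en-1-yl]-2,6-bis(methoxymethoxy)phenyl}heptanal
Product: 35 1-[(4R)-8-chlorooct-1-en-4-yl]-4-[(1R,2S,4E,7S)-7-{2,6-bis(methoxymethoxy)-4-[(1R,2S)-2-methyl-1-(triisopropylsilyloxy)pent-4-en-1-yl]phenyl}-2-methyl-1-(triisopropylsilyloxy)undec-4-en-1-yl]-2,6-bis(methoxymethoxy)benzene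
Conditions: Ph3PCH3Br, KN(SiMe3)2, THF, 0 °C; then 34, 0 °C → rt
Reagents that add atoms: methyltriphenylphosphonium bromide, C[P+](c1ccccc1)(c1ccccc1)c1ccccc1.[Br-]
Why: Double Wittig methylenation converts both aldehydes into the terminal olefins needed for ring closure.

Step 29
Reactants: 35 1-[(4R)-8-chlorooct-1-en-4-yl]-4-[(1R,2S,4E,7S)-7-{2,6-bis(methoxymethoxy)-4-[(1R,2S)-2-methyl-1-(triisopropylsilyloxy)pent-4-en-1-yl]phenyl}-2-methyl-1-(triisopropylsilyloxy)undec-4-en-1-yl]-2,6-bis(methoxymethoxy)benzene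
Product: 36 (1R,2S,4E,7S,14R,15S,17E,20R)-7-butyl-20-(4-chlorobutyl)-2,15-dimethyl-1,14-bis(triisopropylsilyloxy)[7.7]paracyclophane-4,17-diene carrying four ring MOM ethers ortho to C7 and C20
Conditions: second-generation Grubbs catalyst RuCl2(=CHPh)(PCy3)(H2IMes) (10 mol%), CH2Cl2 (1 mM), 40 °C
Reagents that add atoms: none
Why: Ring-closing metathesis of the two terminal olefins at high dilution closes the unstrained 22-membered cyclophane at C17=C18 (head-to-tail is the only mode available); the C20 descriptor reads R here only because the olefin changes CIP ranks.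

Step 30
Reactants: 36 (1R,2S,4E,7S,14R,15S,17E,20R)-7-butyl-20-(4-chlorobutyl)-2,15-dimethyl-1,14-bis(triisopropylsilyloxy)[7.7]paracyclophane-4,17-diene, tetrakis-MOM ether
Product: 37 (1R,2S,7S,14R,15S,20S)-7-butyl-20-(4-chlorobutyl)-2,15-dimethyl-1,14-bis(triisopropylsilyloxy)[7.7]paracyclophane, tetrakis-MOM ether
Conditions: H2 (1 atm), 5% Pt/C, EtOAc, rt
Reagents that add atoms: none
Why: Catalytic hydrogenation saturates both ring olefins; Pt/C in neutral solvent leaves the primary chloride and the benzylic C–O bonds.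

Step 31
Reactants: 37 (1R,2S,7S,14R,15S,20S)-7-butyl-20-(4-chlorobutyl)-2,15-dimethyl-1,14-bis(triisopropylsilyloxy)[7.7]paracyclophane, tetrakis-MOM ether
Product: 38 (1R,2S,7S,14R,15S,20S)-7-butyl-20-(4-chlorobutyl)-2,15-dimethyl[7.7]paracyclophane-1,14-diol, tetrakis-MOM ether
Conditions: n-Bu4NF, THF, rt → 45 °C
Reagents that add atoms: none
Why: Fluoride desilylation frees the two benzylic alcohols without touching C–O configuration, the MOM ethers or the chloride.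

Step 32
Reactants: 38 (1R,2S,7S,14R,15S,20S)-7-butyl-20-(4-chlorobutyl)-2,15-dimethyl[7.7]paracyclophane-1,14-diol, tetrakis-MOM ether
Product: 40 (1R,2S,7S,14R,15S,20S)-7-butyl-20-(4-chlorobutyl)-2,15-dimethyl[7.7]paracyclophane-1,14-diyl dicarbamate, tetrakis-MOM ether, via bis(N-trichloroacetylcarbamate) 39 (not isolated)
Conditions: Cl3CC(O)NCO, CH2Cl2, 0 °C; then K2CO3 (cat.), MeOH, rt
Reagents that add atoms: trichloroacetyl isocyanate, O=C=NC(=O)C(Cl)(Cl)Cl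
Why: Carbamoylation by addition of the alcohols to the very electrophilic acyl isocyanate, then methanolysis of the trichloroacetyl group, gives the primary carbamates with retention because no C–O bond at carbon is broken.

Step 33
Reactants: 40 (1R,2S,7S,14R,15S,20S)-7-butyl-20-(4-chlorobutyl)-2,15-dimethyl[7.7]paracyclophane-1,14-diyl dicarbamate, tetrakis-MOM ether
Product: 41 target, (1R,2S,7S,14R,15S,20S)-7-butyl-20-(4-chlorobutyl)-2,15-dimethyl[7.7]paracyclophane-1,14-diyl dicarbamate with four free ring hydroxyls ortho to C7 and C20 (CNP0117394.1)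
Conditions: 3 M aq. HCl/MeOH (1:4), THF, rt → 35 °C
Reagents that add atoms: none
Why: Acid-catalysed acetal methanolysis removes the four aryl MOM ethers, while the carbamates and the primary chloride are stable because the meta-oxygenated benzylic positions resist ionisation.

## Compound list

1 | 3,5-dihydroxybenzaldehyde | O=Cc1cc(O)cc(O)c1 | starting material
2 | 3,5-bis(methoxymethoxy)benzaldehyde | COCOc1cc(C=O)cc(OCOC)c1 | intermediate
3 | pinacol borate ester of 4 | C=C[C@H](C)[C@@H](OB1OC(C)(C)C(C)(C)O1)c1cc(OCOC)cc(OCOC)c1 | intermediate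
4 | (1R,2S)-1-[3,5-bis(methoxymethoxy)phenyl]-2-methylbut-3-en-1-ol | C=C[C@H](C)[C@@H](O)c1cc(OCOC)cc(OCOC)c1 | intermediate
5 | {[(1R,2S)-1-[3,5-bis(methoxymethoxy)phenyl]-2-methylbut-3-en-1-yl]oxy}triisopropylsilane | C=C[C@H](C)[C@@H](O[Si](C(C)C)(C(C)C)C(C)C)c1cc(OCOC)cc(OCOC)c1 | intermediate
6 | B-alkyl-9-BBN borane from 5, 9-[(3S,4R)-4-aryl-3-methyl-4-(TIPSO)butyl]-9-borabicyclo[3.3.1]nonane | C(C[C@H](C)[C@@H](O[Si](C(C)C)(C(C)C)C(C)C)c1cc(OCOC)cc(OCOC)c1)B1C2CCCC1CCC2 | intermediate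
7 | (3S,4R)-4-[3,5-bis(methoxymethoxy)phenyl]-3-methyl-4-(triisopropylsilyloxy)butan-1-ol | OCC[C@H](C)[C@@H](O[Si](C(C)C)(C(C)C)C(C)C)c1cc(OCOC)cc(OCOC)c1 | intermediate
8 | (1R,2S)-1-[3,5-bis(methoxymethoxy)phenyl]-4-(tert-butyldimethylsilyloxy)-2-methyl-1-(triisopropylsilyloxy)butane | CC(C)(C)[Si](C)(C)OCC[C@H](C)[C@@H](O[Si](C(C)C)(C(C)C)C(C)C)c1cc(OCOC)cc(OCOC)c1 | intermediate
9 | 4-lithio arene from 8 (Ar–Li) | CC(C)(C)[Si](C)(C)OCC[C@H](C)[C@@H](O[Si](C(C)C)(C(C)C)C(C)C)c1cc(OCOC)c([Li])c(OCOC)c1 | intermediate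
10 | Ar–CHO, 4-[(1R,2S)-4-(tert-butyldimethylsilyloxy)-2-methyl-1-(triisopropylsilyloxy)butyl]-2,6-bis(methoxymethoxy)benzaldehyde | CC(C)(C)[Si](C)(C)OCC[C@H](C)[C@@H](O[Si](C(C)C)(C(C)C)C(C)C)c1cc(OCOC)c(C=O)c(OCOC)c1 | intermediate
11 | (1E)-1-Ar-pent-1-en-3-one | CC(C)(C)[Si](C)(C)OCC[C@H](C)[C@@H](O[Si](C(C)C)(C(C)C)C(C)C)c1cc(OCOC)c(/C=C/C(=O)CC)c(OCOC)c1 | intermediate
12 | (1E,3R)-1-Ar-pent-1-en-3-ol | CC(C)(C)[Si](C)(C)OCC[C@H](C)[C@@H](O[Si](C(C)C)(C(C)C)C(C)C)c1cc(OCOC)c(/C=C/[C@H](O)CC)c(OCOC)c1 | intermediate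
13 | ketene N,O-acetal of 12, (1E,3R)-1-Ar-3-{[1-(dimethylamino)ethenyl]oxy}pent-1-ene | CC(C)(C)[Si](C)(C)OCC[C@H](C)[C@@H](O[Si](C(C)C)(C(C)C)C(C)C)c1cc(OCOC)c(/C=C/[C@H](OC(=C)N(C)C)CC)c(OCOC)c1 | intermediate
14 | (3R,4E)-3-Ar-N,N-dimethylhept-4-enamide | CC(C)(C)[Si](C)(C)OCC[C@H](C)[C@@H](O[Si](C(C)C)(C(C)C)C(C)C)c1cc(OCOC)c([C@H](CC(=O)N(C)C)/C=C/CC)c(OCOC)c1 | intermediate
15 | (3S)-3-Ar-N,N-dimethylheptanamide | CC(C)(C)[Si](C)(C)OCC[C@H](C)[C@@H](O[Si](C(C)C)(C(C)C)C(C)C)c1cc(OCOC)c([C@H](CC(=O)N(C)C)CCCC)c(OCOC)c1 | intermediate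
16 | (3S)-3-Ar-heptan-1-ol | CC(C)(C)[Si](C)(C)OCC[C@H](C)[C@@H](O[Si](C(C)C)(C(C)C)C(C)C)c1cc(OCOC)c([C@H](CCO)CCCC)c(OCOC)c1 | intermediate
17 | 5-{[(3S)-3-Ar-heptyl]sulfanyl}-1-phenyl-1H-tetrazole | CC(C)(C)[Si](C)(C)OCC[C@H](C)[C@@H](O[Si](C(C)C)(C(C)C)C(C)C)c1cc(OCOC)c([C@H](CCSc2nnnn2-c2ccccc2)CCCC)c(OCOC)c1 | intermediate
18 | 5-{[(3S)-3-Ar-heptyl]sulfonyl}-1-phenyl-1H-tetrazole | CC(C)(C)[Si](C)(C)OCC[C@H](C)[C@@H](O[Si](C(C)C)(C(C)C)C(C)C)c1cc(OCOC)c([C@H](CCS(=O)(=O)c2nnnn2-c2ccccc2)CCCC)c(OCOC)c1 | intermediate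
19 | ethyl (4E)-5-Ar-3-oxopent-4-enoate | CC(C)(C)[Si](C)(C)OCC[C@H](C)[C@@H](O[Si](C(C)C)(C(C)C)C(C)C)c1cc(OCOC)c(/C=C/C(=O)CC(=O)OCC)c(OCOC)c1 | intermediate
20 | ethyl (3S,4E)-5-Ar-3-hydroxypent-4-enoate | CC(C)(C)[Si](C)(C)OCC[C@H](C)[C@@H](O[Si](C(C)C)(C(C)C)C(C)C)c1cc(OCOC)c(/C=C/[C@@H](O)CC(=O)OCC)c(OCOC)c1 | intermediate
21 | (3S,4E)-5-Ar-pent-4-ene-1,3-diol | CC(C)(C)[Si](C)(C)OCC[C@H](C)[C@@H](O[Si](C(C)C)(C(C)C)C(C)C)c1cc(OCOC)c(/C=C/[C@@H](O)CCO)c(OCOC)c1 | intermediate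
22 | (3S,4E)-5-Ar-3-hydroxypent-4-en-1-yl acetate | CC(C)(C)[Si](C)(C)OCC[C@H](C)[C@@H](O[Si](C(C)C)(C(C)C)C(C)C)c1cc(OCOC)c(/C=C/[C@@H](O)CCOC(C)=O)c(OCOC)c1 | intermediate
23 | ketene N,O-acetal of 22, (3S,4E)-5-Ar-3-{[1-(dimethylamino)ethenyl]oxy}pent-4-en-1-yl acetate | CC(C)(C)[Si](C)(C)OCC[C@H](C)[C@@H](O[Si](C(C)C)(C(C)C)C(C)C)c1cc(OCOC)c(/C=C/[C@@H](OC(=C)N(C)C)CCOC(C)=O)c(OCOC)c1 | intermediate
24 | (3E,5S)-5-Ar-7-(dimethylamino)-7-oxohept-3-en-1-yl acetate | CC(C)(C)[Si](C)(C)OCC[C@H](C)[C@@H](O[Si](C(C)C)(C(C)C)C(C)C)c1cc(OCOC)c([C@@H](CC(=O)N(C)C)/C=C/CCOC(C)=O)c(OCOC)c1 | intermediate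
25 | (5R)-5-Ar-7-(dimethylamino)-7-oxoheptyl acetate | CC(C)(C)[Si](C)(C)OCC[C@H](C)[C@@H](O[Si](C(C)C)(C(C)C)C(C)C)c1cc(OCOC)c([C@@H](CC(=O)N(C)C)CCCCOC(C)=O)c(OCOC)c1 | intermediate
26 | (3R)-3-Ar-7-hydroxy-N,N-dimethylheptanamide | CC(C)(C)[Si](C)(C)OCC[C@H](C)[C@@H](O[Si](C(C)C)(C(C)C)C(C)C)c1cc(OCOC)c([C@@H](CC(=O)N(C)C)CCCCO)c(OCOC)c1 | intermediate
27 | (3R)-3-Ar-7-chloro-N,N-dimethylheptanamide | CC(C)(C)[Si](C)(C)OCC[C@H](C)[C@@H](O[Si](C(C)C)(C(C)C)C(C)C)c1cc(OCOC)c([C@@H](CC(=O)N(C)C)CCCCCl)c(OCOC)c1 | intermediate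
28 | (3R)-7-chloro-3-{4-[(1R,2S)-4-hydroxy-2-methyl-1-(triisopropylsilyloxy)butyl]-2,6-bis(methoxymethoxy)phenyl}-N,N-dimethylheptanamide | OCC[C@H](C)[C@@H](O[Si](C(C)C)(C(C)C)C(C)C)c1cc(OCOC)c([C@@H](CC(=O)N(C)C)CCCCCl)c(OCOC)c1 | intermediate
29 | (3R)-7-chloro-3-{2,6-bis(methoxymethoxy)-4-[(1R,2S)-2-methyl-4-oxo-1-(triisopropylsilyloxy)butyl]phenyl}-N,N-dimethylheptanamide | O=CC[C@H](C)[C@@H](O[Si](C(C)C)(C(C)C)C(C)C)c1cc(OCOC)c([C@@H](CC(=O)N(C)C)CCCCCl)c(OCOC)c1 | intermediate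
30 | potassiated sulfone, potassium α-sulfonyl carbanion of 18 | CC(C)(C)[Si](C)(C)OCC[C@H](C)[C@@H](O[Si](C(C)C)(C(C)C)C(C)C)c1cc(OCOC)c([C@H](C[CH-]S(=O)(=O)c2nnnn2-c2ccccc2)CCCC)c(OCOC)c1.[K+] | intermediate
31 | (3R)-3-{4-[(1R,2S,4E,7S)-7-Ar-2-methyl-1-(triisopropylsilyloxy)undec-4-en-1-yl]-2,6-bis(methoxymethoxy)phenyl}-7-chloro-N,N-dimethylheptanamide (C4=C5 formed; C17 as CH2OTBS; C18 as CONMe2) | CC(C)(C)[Si](C)(C)OCC[C@H](C)[C@@H](O[Si](C(C)C)(C(C)C)C(C)C)c1cc(OCOC)c([C@@H](CCCC)C/C=C/C[C@H](C)[C@@H](O[Si](C(C)C)(C(C)C)C(C)C)c2cc(OCOC)c([C@@H](CC(=O)N(C)C)CCCCCl)c(OCOC)c2)c(OCOC)c1 | intermediate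
32 | (3R)-3-{4-[(1R,2S,4E,7S)-7-Ar-2-methyl-1-(triisopropylsilyloxy)undec-4-en-1-yl]-2,6-bis(methoxymethoxy)phenyl}-7-chloroheptanal (C18 as CHO) | CC(C)(C)[Si](C)(C)OCC[C@H](C)[C@@H](O[Si](C(C)C)(C(C)C)C(C)C)c1cc(OCOC)c([C@@H](CCCC)C/C=C/C[C@H](C)[C@@H](O[Si](C(C)C)(C(C)C)C(C)C)c2cc(OCOC)c([C@@H](CC=O)CCCCCl)c(OCOC)c2)c(OCOC)c1 | intermediate
33 | (3R)-7-chloro-3-{4-[(1R,2S,4E,7S)-7-{4-[(1R,2S)-4-hydroxy-2-methyl-1-(triisopropylsilyloxy)butyl]-2,6-bis(methoxymethoxy)phenyl}-2-methyl-1-(triisopropylsilyloxy)undec-4-en-1-yl]-2,6-bis(methoxymethoxy)phenyl}heptanal (C17 as CH2OH) | OCC[C@H](C)[C@@H](O[Si](C(C)C)(C(C)C)C(C)C)c1cc(OCOC)c([C@@H](CCCC)C/C=C/C[C@H](C)[C@@H](O[Si](C(C)C)(C(C)C)C(C)C)c2cc(OCOC)c([C@@H](CC=O)CCCCCl)c(OCOC)c2)c(OCOC)c1 | intermediate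
34 | (3R)-7-chloro-3-{4-[(1R,2S,4E,7S)-7-{2,6-bis(methoxymethoxy)-4-[(1R,2S)-2-methyl-4-oxo-1-(triisopropylsilyloxy)butyl]phenyl}-2-methyl-1-(triisopropylsilyloxy)undec-4-en-1-yl]-2,6-bis(methoxymethoxy)phenyl}heptanal (C17/C18 dialdehyde) | O=CC[C@H](C)[C@@H](O[Si](C(C)C)(C(C)C)C(C)C)c1cc(OCOC)c([C@@H](CCCC)C/C=C/C[C@H](C)[C@@H](O[Si](C(C)C)(C(C)C)C(C)C)c2cc(OCOC)c([C@@H](CC=O)CCCCCl)c(OCOC)c2)c(OCOC)c1 | intermediate
35 | 1-[(4R)-8-chlorooct-1-en-4-yl]-4-[(1R,2S,4E,7S)-7-{2,6-bis(methoxymethoxy)-4-[(1R,2S)-2-methyl-1-(triisopropylsilyloxy)pent-4-en-1-yl]phenyl}-2-methyl-1-(triisopropylsilyloxy)undec-4-en-1-yl]-2,6-bis(methoxymethoxy)benzene | C=CC[C@H](C)[C@@H](O[Si](C(C)C)(C(C)C)C(C)C)c1cc(OCOC)c([C@@H](CCCC)C/C=C/C[C@H](C)[C@@H](O[Si](C(C)C)(C(C)C)C(C)C)c2cc(OCOC)c([C@@H](CC=C)CCCCCl)c(OCOC)c2)c(OCOC)c1 | intermediate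
36 | (1R,2S,4E,7S,14R,15S,17E,20R)-7-butyl-20-(4-chlorobutyl)-2,15-dimethyl-1,14-bis(triisopropylsilyloxy)[7.7]paracyclophane-4,17-diene, four ring MOM ethers ortho to C7 and C20 | C1/C=C/C[C@H](C)[C@@H](O[Si](C(C)C)(C(C)C)C(C)C)c2cc(OCOC)c(c(OCOC)c2)[C@@H](CCCC)C/C=C/C[C@H](C)[C@@H](O[Si](C(C)C)(C(C)C)C(C)C)c2cc(OCOC)c(c(OCOC)c2)[C@@H]1CCCCCl | intermediate
37 | (1R,2S,7S,14R,15S,20S)-7-butyl-20-(4-chlorobutyl)-2,15-dimethyl-1,14-bis(triisopropylsilyloxy)[7.7]paracyclophane, tetrakis-MOM ether | C1CCC[C@H](C)[C@@H](O[Si](C(C)C)(C(C)C)C(C)C)c2cc(OCOC)c(c(OCOC)c2)[C@@H](CCCC)CCCC[C@H](C)[C@@H](O[Si](C(C)C)(C(C)C)C(C)C)c2cc(OCOC)c(c(OCOC)c2)[C@@H]1CCCCCl | intermediate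
38 | (1R,2S,7S,14R,15S,20S)-7-butyl-20-(4-chlorobutyl)-2,15-dimethyl[7.7]paracyclophane-1,14-diol, tetrakis-MOM ether | C1CCC[C@H](C)[C@@H](O)c2cc(OCOC)c(c(OCOC)c2)[C@@H](CCCC)CCCC[C@H](C)[C@@H](O)c2cc(OCOC)c(c(OCOC)c2)[C@@H]1CCCCCl | intermediate
39 | bis(N-trichloroacetylcarbamate) of 38 | C1CCC[C@H](C)[C@@H](OC(=O)NC(=O)C(Cl)(Cl)Cl)c2cc(OCOC)c(c(OCOC)c2)[C@@H](CCCC)CCCC[C@H](C)[C@@H](OC(=O)NC(=O)C(Cl)(Cl)Cl)c2cc(OCOC)c(c(OCOC)c2)[C@@H]1CCCCCl | intermediate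
40 | (1R,2S,7S,14R,15S,20S)-7-butyl-20-(4-chlorobutyl)-2,15-dimethyl[7.7]paracyclophane-1,14-diyl dicarbamate, tetrakis-MOM ether | C1CCC[C@H](C)[C@@H](OC(N)=O)c2cc(OCOC)c(c(OCOC)c2)[C@@H](CCCC)CCCC[C@H](C)[C@@H](OC(N)=O)c2cc(OCOC)c(c(OCOC)c2)[C@@H]1CCCCCl | intermediate
41 | (1R,2S,7S,14R,15S,20S)-7-butyl-20-(4-chlorobutyl)-2,15-dimethyl[7.7]paracyclophane-1,14-diyl dicarbamate with four free ring hydroxyls (CNP0117394.1) | CCCC[C@H]1CCCC[C@H](C)[C@@H](OC(N)=O)c2cc(O)c(c(O)c2)[C@H](CCCCCl)CCCC[C@H](C)[C@@H](OC(N)=O)c2cc(O)c1c(O)c2 | target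

## Step count and risks

Total step count: 33. Longest linear sequence: 26 steps (1–6, 14–23, 24–33).

The three steps most likely to fail:

Step 15 (ketoreductase reduction of 19). The substrate is large and very lipophilic, so activity in aqueous buffer may be poor. The fallback sets out from 19 and comes back at 20. It moves the enzymatic stereoselection into organic solvent as a kinetic resolution. Luche reduction of 19 (NaBH4, CeCl3·7H2O, MeOH, −40 °C) gives 20 together with its C3 epimer, ethyl (3R,4E)-5-Ar-3-hydroxypent-4-enoate F1. A lipase (Burkholderia cepacia lipase, vinyl acetate, MTBE, 30 °C) acetylates only the 3R epimer, giving ethyl (3R,4E)-3-acetoxy-5-Ar-pent-4-enoate F2. Unreacted 20 is separated from F2 by chromatography and rejoins the route at step 16.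

Step 18 (Eschenmoser–Claisen onto the di-ortho-substituted styrenyl terminus; step 9 is the same reaction on the simpler substrate). If the thermal rearrangement is sluggish or the allylic alcohol decomposes at 140 °C, the fallback switches to the low-temperature ester-enolate manifold. It sets out from 22 and comes back at 24. Acetylation (Ac2O, pyridine, DMAP) gives (3S,4E)-5-Ar-pent-4-ene-1,3-diyl diacetate F3. LiN(SiMe3)2 (2.5 equiv) with Me3SiCl/Et3N in THF at −78 °C converts both acetates into the bis(trimethylsilyl ketene acetal) F4. Warming to 50 °C brings about the Ireland–Claisen rearrangement of the allylic half to the trimethylsilyl ester F5. Aqueous acid work-up returns the spectator ketene acetal to the acetate and gives (3S,4E)-7-acetoxy-3-Ar-hept-4-enoic acid F6. Amide coupling of F6 with Me2NH·HCl (EDC·HCl, HOBt, i-Pr2NEt, CH2Cl2) gives 24.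

Step 33 (MOM removal in the presence of the two benzylic carbamates). If acid causes benzylic solvolysis of the carbamates, the order of the last operations is changed. The fallback sets out from 38 and comes back at 41. The MOM ethers are cleaved first (3 M HCl, MeOH, THF) to give (1R,2S,7S,14R,15S,20S)-7-butyl-20-(4-chlorobutyl)-2,15-dimethyl[7.7]paracyclophane-1,14-diol with four free phenols, hexol F7. Excess Cl3CC(O)NCO acylates all six hydroxyls to the hexakis(N-trichloroacetylcarbamate) F8. K2CO3 in MeOH removes the trichloroacetyl groups to give the hexacarbamate F9 and then methanolyses its four base-labile aryl carbamates. The two alkyl carbamates survive, so 41 is obtained directly.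

Further compounds
F1 | step 15 | ethyl (3R,4E)-5-Ar-3-hydroxypent-4-enoate (C3 epimer of 20) | CC(C)(C)[Si](C)(C)OCC[C@H](C)[C@@H](O[Si](C(C)C)(C(C)C)C(C)C)c1cc(OCOC)c(/C=C/[C@H](O)CC(=O)OCC)c(OCOC)c1
F2 | step 15 | ethyl (3R,4E)-3-acetoxy-5-Ar-pent-4-enoate | CC(C)(C)[Si](C)(C)OCC[C@H](C)[C@@H](O[Si](C(C)C)(C(C)C)C(C)C)c1cc(OCOC)c(/C=C/[C@H](OC(C)=O)CC(=O)OCC)c(OCOC)c1
F3 | step 18 | (3S,4E)-5-Ar-pent-4-ene-1,3-diyl diacetate | CC(C)(C)[Si](C)(C)OCC[C@H](C)[C@@H](O[Si](C(C)C)(C(C)C)C(C)C)c1cc(OCOC)c(/C=C/[C@@H](OC(C)=O)CCOC(C)=O)c(OCOC)c1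
F4 | step 18 | bis(trimethylsilyl ketene acetal) of F3 | CC(C)(C)[Si](C)(C)OCC[C@H](C)[C@@H](O[Si](C(C)C)(C(C)C)C(C)C)c1cc(OCOC)c(/C=C/[C@@H](OC(=C)O[Si](C)(C)C)CCOC(=C)O[Si](C)(C)C)c(OCOC)c1
F5 | step 18 | trimethylsilyl (3S,4E)-3-Ar-7-{[1-(trimethylsilyloxy)ethenyl]oxy}hept-4-enoate | CC(C)(C)[Si](C)(C)OCC[C@H](C)[C@@H](O[Si](C(C)C)(C(C)C)C(C)C)c1cc(OCOC)c([C@@H](CC(=O)O[Si](C)(C)C)/C=C/CCOC(=C)O[Si](C)(C)C)c(OCOC)c1
F6 | step 18 | (3S,4E)-7-acetoxy-3-Ar-hept-4-enoic acid | CC(C)(C)[Si](C)(C)OCC[C@H](C)[C@@H](O[Si](C(C)C)(C(C)C)C(C)C)c1cc(OCOC)c([C@@H](CC(=O)O)/C=C/CCOC(C)=O)c(OCOC)c1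
F7 | step 33 | (1R,2S,7S,14R,15S,20S)-7-butyl-20-(4-chlorobutyl)-2,15-dimethyl[7.7]paracyclophane-1,14-diol with four free ring hydroxyls (hexol) | C1CCC[C@H](C)[C@@H](O)c2cc(O)c(c(O)c2)[C@@H](CCCC)CCCC[C@H](C)[C@@H](O)c2cc(O)c(c(O)c2)[C@@H]1CCCCCl
F8 | step 33 | hexakis(N-trichloroacetylcarbamate) of F7 | C1CCC[C@H](C)[C@@H](OC(=O)NC(=O)C(Cl)(Cl)Cl)c2cc(OC(=O)NC(=O)C(Cl)(Cl)Cl)c(c(OC(=O)NC(=O)C(Cl)(Cl)Cl)c2)[C@@H](CCCC)CCCC[C@H](C)[C@@H](OC(=O)NC(=O)C(Cl)(Cl)Cl)c2cc(OC(=O)NC(=O)C(Cl)(Cl)Cl)c(c(OC(=O)NC(=O)C(Cl)(Cl)Cl)c2)[C@@H]1CCCCCl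
F9 | step 33 | hexacarbamate of F7 (two alkyl and four aryl carbamates) | C1CCC[C@H](C)[C@@H](OC(N)=O)c2cc(OC(N)=O)c(c(OC(N)=O)c2)[C@@H](CCCC)CCCC[C@H](C)[C@@H](OC(N)=O)c2cc(OC(N)=O)c(c(OC(N)=O)c2)[C@@H]1CCCCCl
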